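**Retrosynthetic overview**

1. Locants (final skeleton): ring A = trimethoxybenzene (C1–C4, C4a, C9a); ring B = seven-membered ring (spiro C5, C6H2, C7HMe, C8HMe, C9HOH, C9a, C4a); ring C = dienone (C1' = C5, C2'/C6' = CH, C3'/C5' = C–OMe, C4' = C=O).
2. 23 ⇐ 22 (Si–O cleavage at C9) ⇐ 21 (C4' silyl carbinol to ketone).
3. Key disconnection C1'–C2' of ring C, made in the same flask directly after C4a–C5 of ring B: 21 ⇐ open-chain aryl bromide 16, a β-methoxy enone whose carbonyl carbon becomes C5.
4. 16 ⇐ Weinreb amide 7 + alkyne 13 (ynone, then MeOH); 7 ⇐ δ-lactone 5 ⇐ dihydropyranone 4 (acrylate RCM) ⇐ aldehyde 1; C9/C8 come from syn-crotylation, C7 from cuprate addition anti to the C8 methyl on the lactone.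
5. Enabling feature: C5 is benzylic to ring A (OMe ortho and para to C4a) and bears two identical enol-ether arms C2'=C3'(OMe) and C6'=C5'(OMe); one arm can therefore be the O-methylated enone of a Stork–Danheiser addition (cation at C5 conjugated with C6'=C5'–OMe), the other a nucleophilic enol ether that closes the ring through C2'. Ring order: A (purchased), then B and C in one operation.

Key step: step 12

Remark: the silyloxy carbon that becomes C4' is introduced racemic with alkyne 13, so 15–21 are carried as both epimers at that carbon; step 13 turns it into the carbonyl carbon and removes the mixture.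

**Route**

Step 1
Reactants: 1 2-bromo-3,4,5-trimethoxybenzaldehyde
Product: 2 (1R,2S)-1-(2-bromo-3,4,5-trimethoxyphenyl)-2-methylbut-3-en-1-ol
Conditions: cis-2-butene, n-BuLi, KOt-Bu, THF, −78 → −45 °C; (+)-Ipc2BOMe, −78 °C; BF3·OEt2; 1, −78 °C; then NaOH, H2O2
Reagents that add atoms: (Z)-crotyldiisopinocampheylborane, C/C=C\CB([C@H]1C[C@H]2C[C@@H]([C@@H]1C)C2(C)C)[C@H]1C[C@H]2C[C@@H]([C@@H]1C)C2(C)C, made in the flask from cis-2-butene, C/C=C\C
Why: Brown asymmetric crotylboration through a closed chair transition state, so the Z-crotyl geometry gives the syn relation of the future C9 and C8, and the isopinocampheyl groups of the reagent from (+)-Ipc2BOMe select the aldehyde face that gives the 1R carbinol.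

Step 2
Reactants: 2 (1R,2S)-1-(2-bromo-3,4,5-trimethoxyphenyl)-2-methylbut-3-en-1-ol
Product: 3 (1R,2S)-1-(2-bromo-3,4,5-trimethoxyphenyl)-2-methylbut-3-en-1-yl acrylate
Conditions: acryloyl chloride, Et3N, DMAP (cat.), CH2Cl2, 0 °C
Reagents that add atoms: acryloyl chloride, C=CC(=O)Cl
Why: DMAP-catalysed O-acylation of the secondary alcohol installs the second alkene for metathesis without touching either stereocentre.

Step 3
Reactants: 3 (1R,2S)-1-(2-bromo-3,4,5-trimethoxyphenyl)-2-methylbut-3-en-1-yl acrylate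
Product: 4 (5S,6R)-6-(2-bromo-3,4,5-trimethoxyphenyl)-5-methyl-5,6-dihydro-2H-pyran-2-one
Conditions: second-generation Grubbs catalyst (cat.), CH2Cl2, 40 °C
Reagents that add atoms: none
Why: ring-closing metathesis of the acrylate and the terminal alkene gives the six-membered unsaturated lactone with loss of ethylene, a standard entry to 5,6-dihydropyran-2-ones.

Step 4
Reactants: 4 (5S,6R)-6-(2-bromo-3,4,5-trimethoxyphenyl)-5-methyl-5,6-dihydro-2H-pyran-2-one
Product: 5 (4R,5S,6R)-6-(2-bromo-3,4,5-trimethoxyphenyl)-4,5-dimethyltetrahydro-2H-pyran-2-one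
Conditions: MeLi, CuI, Et2O, −78 → −30 °C; then NH4Cl (aq)
Reagents that add atoms: lithium dimethylcuprate, [Li+].C[Cu-]C, made in the flask from MeLi, [Li]C
Why: Gilman cuprate 1,4-addition to the unsaturated δ-lactone takes place on the half-chair anti to the neighbouring pseudoaxial methyl group, so the new methyl stereocentre (future C7) is set trans to it by the ring.

Step 5
Reactants: 5 (4R,5S,6R)-6-(2-bromo-3,4,5-trimethoxyphenyl)-4,5-dimethyltetrahydro-2H-pyran-2-one
Product: 6 (3R,4S,5R)-5-(2-bromo-3,4,5-trimethoxyphenyl)-5-hydroxy-N-methoxy-N,3,4-trimethylpentanamide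
Conditions: MeNH(OMe)·HCl, AlMe3, CH2Cl2, 0 °C → rt; then potassium sodium tartrate (aq)
Reagents that add atoms: N,O-dimethylhydroxylamine hydrochloride, CNOC.Cl
Why: Weinreb aminolysis of the lactone by the aluminium amide opens the ring to the δ-hydroxy Weinreb amide without epimerisation, the lactone carbonyl carbon being the future spiro carbon C5.

Step 6
Reactants: 6 (3R,4S,5R)-5-(2-bromo-3,4,5-trimethoxyphenyl)-5-hydroxy-N-methoxy-N,3,4-trimethylpentanamide
Product: 7 (3R,4S,5R)-5-(2-bromo-3,4,5-trimethoxyphenyl)-N-methoxy-N,3,4-trimethyl-5-[(triisopropylsilyl)oxy]pentanamide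
Conditions: TIPSOTf, 2,6-lutidine, CH2Cl2, 0 °C → rt
Reagents that add atoms: triisopropylsilyl triflate, CC(C)[Si](C(C)C)(C(C)C)OS(=O)(=O)C(F)(F)F
Why: silylation of the benzylic alcohol with a bulky group stops relactonisation, resists retro-Brook migration to the later ortho-lithio carbon and keeps this oxygen from acting as a neighbouring nucleophile in step 12.

Step 7
Reactants: 8 methyl vinyl ether; 9 3-(trimethylsilyl)prop-2-ynal
Product: 11 4-methoxy-1-(trimethylsilyl)pent-4-en-1-yn-3-ol (racemic), via (1-methoxyvinyl)lithium 10 (not isolated)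
Conditions: 8, t-BuLi, THF, −78 → 0 °C; then 9, −78 °C; then H2O
Reagents that add atoms: none
Why: α-lithiation of the vinyl ether (acyl-anion equivalent) and 1,2-addition to the ynal give the carbinol that carries the future C2', C3'(OMe) and C4' with the enol ether already in place.

Step 8
Reactants: 11 4-methoxy-1-(trimethylsilyl)pent-4-en-1-yn-3-ol (racemic)
Product: 12 tert-butyl{[4-methoxy-1-(trimethylsilyl)pent-4-en-1-yn-3-yl]oxy}dimethylsilane (racemic)
Conditions: TBSCl, imidazole, DMF, rt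
Reagents that add atoms: tert-butyldimethylsilyl chloride, CC(C)(C)[Si](C)(C)Cl
Why: standard silylation under basic conditions protects the carbinol while the acid-labile enol ether is left alone.

Step 9
Reactants: 12 tert-butyl{[4-methoxy-1-(trimethylsilyl)pent-4-en-1-yn-3-yl]oxy}dimethylsilane (racemic)
Product: 13 tert-butyl[(4-methoxypent-4-en-1-yn-3-yl)oxy]dimethylsilane (racemic)
Conditions: K2CO3 (cat.), MeOH, 0 °C → rt
Reagents that add atoms: none
Why: base-catalysed methanolysis cleaves only the alkynyl C–Si bond, freeing the terminal alkyne while the TBS ether and the enol ether survive.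

Step 10
Reactants: 13 tert-butyl[(4-methoxypent-4-en-1-yn-3-yl)oxy]dimethylsilane (racemic); 7 (3R,4S,5R)-5-(2-bromo-3,4,5-trimethoxyphenyl)-N-methoxy-N,3,4-trimethyl-5-[(triisopropylsilyl)oxy]pentanamide
Product: 15 (8R,9S,10R)-10-(2-bromo-3,4,5-trimethoxyphenyl)-3-[(tert-butyldimethylsilyl)oxy]-2-methoxy-8,9-dimethyl-10-[(triisopropylsilyl)oxy]dec-1-en-4-yn-6-one (both C3 epimers), via lithium acetylide 14 (not isolated)
Conditions: 13, n-BuLi, THF, −78 °C; then 7, −78 → 0 °C; then H2O
Reagents that add atoms: none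
Why: Weinreb ketone synthesis, in which the acetylide adds once because the chelated tetrahedral intermediate lasts until work-up, and the aryl bromide is inert to the acetylide.

Step 11
Reactants: 15 (8R,9S,10R)-10-(2-bromo-3,4,5-trimethoxyphenyl)-3-[(tert-butyldimethylsilyl)oxy]-2-methoxy-8,9-dimethyl-10-[(triisopropylsilyl)oxy]dec-1-en-4-yn-6-one (both C3 epimers)
Product: 16 (4E,8R,9S,10R)-10-(2-bromo-3,4,5-trimethoxyphenyl)-3-[(tert-butyldimethylsilyl)oxy]-2,4-dimethoxy-8,9-dimethyl-10-[(triisopropylsilyl)oxy]deca-1,4-dien-6-one (both C3 epimers)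
Conditions: MeOH, DABCO (cat.), CH2Cl2, rt
Reagents that add atoms: methanol, CO
Why: amine-catalysed oxa-Michael addition of methanol to the ynone gives the β-methoxy enone (vinylogous ester) as the thermodynamically preferred E isomer, which places the two chain ends that must become C4' and C5 cis across the new double bond.

Step 12
Reactants: 16 (4E,8R,9S,10R)-10-(2-bromo-3,4,5-trimethoxyphenyl)-3-[(tert-butyldimethylsilyl)oxy]-2,4-dimethoxy-8,9-dimethyl-10-[(triisopropylsilyl)oxy]deca-1,4-dien-6-one (both C3 epimers)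
Product: 21 (7R,8S,9R)-4'-[(tert-butyldimethylsilyl)oxy]-2,3,3',4,5'-pentamethoxy-7,8-dimethyl-9-[(triisopropylsilyl)oxy]-6,7,8,9-tetrahydrospiro[benzo[7]annulene-5,1'-cyclohexa[2,5]diene] (both C4' epimers), via aryllithium 17 (not isolated), via lithium alkoxide 18 (not isolated), via tertiary trifluoroacetate 19 (not isolated), via methoxyallyl cation 20 (not isolated)
Conditions: t-BuLi (2.1 equiv), THF/Et2O/pentane, −100 °C; then 2,6-lutidine, (CF3CO)2O, −78 → −20 °C
Reagents that add atoms: none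
Why: Proposed new method: Br–Li exchange gives aryllithium 17, whose 1,2-addition to the vinylogous-ester carbonyl closes ring B in a 7-exo-trig Parham cyclization, and O-trifluoroacetylation of alkoxide 18 followed by ionisation of 19 gives the 1-methoxyallyl cation 20 of a Stork–Danheiser addition, here generated without water so that its usual hydrolysis to the enone is interrupted. The 1-methoxyvinyl group then attacks the benzylic terminus of 20 (future C5) through its terminal carbon (future C2') in a 6-endo-trig cation–olefin closure of ring C, and loss of a proton from C2' to 2,6-lutidine restores the enol ether, so both C–OMe enol ethers of ring C are in place at once. The closest known reaction types are the Parham cyclization of aryllithiums on to internal carbonyl groups, the Stork–Danheiser addition of organolithiums to β-alkoxy enones and Prins-type cyclizations of enol ethers on to stabilised cations. No lasting stereocentre is formed: the spiro carbon C5 carries two constitutionally identical ring C arms, the silyloxy carbon C4' remains a mixture of epimers that step 13 erases, and C7–C9 are untouched. The step needs halogen–metal exchange before carbonyl attack by t-BuLi and ring closure before proton transfer from C6 (secured by −100 °C, the low electrophilicity of the vinylogous ester and the intramolecular seven-membered addition), and C- rather than O-capture of 20 (secured by the bulky silyl ethers, by the E geometry of 16 that holds the future C4' and C5 cis across C5'=C6', and by the fact that attack at the other cation terminus would need a four-membered ring). Both ortho positions of the ring A carbon bonded to C5 are substituted, which closes off Friedel–Crafts or Nazarov-type escape routes of the cation.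

Step 13
Reactants: 21 (7R,8S,9R)-4'-[(tert-butyldimethylsilyl)oxy]-2,3,3',4,5'-pentamethoxy-7,8-dimethyl-9-[(triisopropylsilyl)oxy]-6,7,8,9-tetrahydrospiro[benzo[7]annulene-5,1'-cyclohexa[2,5]diene] (both C4' epimers)
Product: 22 (7R,8S,9R)-2,3,3',4,5'-pentamethoxy-7,8-dimethyl-9-[(triisopropylsilyl)oxy]-6,7,8,9-tetrahydrospiro[benzo[7]annulene-5,1'-cyclohexa[2,5]dien]-4'-one
Conditions: DDQ, CH2Cl2/pH 7 phosphate buffer, 0 °C
Reagents that add atoms: none
Why: DDQ oxidation of an allylic silyl ether, in which hydride abstraction from the doubly allylic, silyloxy-bearing C4'–H gives a silyloxy pentadienyl cation that loses the silyl group to water and leaves the cross-conjugated dienone; both epimers converge, and a conjugated silyl dienol ether isomer of 21 would be oxidised to the same dienone.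

Step 14
Reactants: 22 (7R,8S,9R)-2,3,3',4,5'-pentamethoxy-7,8-dimethyl-9-[(triisopropylsilyl)oxy]-6,7,8,9-tetrahydrospiro[benzo[7]annulene-5,1'-cyclohexa[2,5]dien]-4'-one
Product: 23 (7R,8S,9R)-9-hydroxy-2,3,3',4,5'-pentamethoxy-7,8-dimethyl-6,7,8,9-tetrahydrospiro[benzo[7]annulene-5,1'-cyclohexa[2,5]dien]-4'-one (CNP0288561.1)
Conditions: HF·pyridine, pyridine, THF, 0 °C → rt
Reagents that add atoms: none
Why: fluoride cleavage of the silyl ether under buffered, non-basic conditions frees the C9 alcohol with retention, while the dienone and its α-methoxy enol ethers are not exposed to alkoxide.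

**Compound list**

1 | 2-bromo-3,4,5-trimethoxybenzaldehyde | O=Cc1cc(OC)c(OC)c(OC)c1Br | starting material
2 | (1R,2S)-1-(2-bromo-3,4,5-trimethoxyphenyl)-2-methylbut-3-en-1-ol | C=C[C@H](C)[C@@H](O)c1cc(OC)c(OC)c(OC)c1Br | intermediate
3 | (1R,2S)-1-(2-bromo-3,4,5-trimethoxyphenyl)-2-methylbut-3-en-1-yl acrylate | C=C[C@H](C)[C@@H](OC(=O)C=C)c1cc(OC)c(OC)c(OC)c1Br | intermediate
4 | (5S,6R)-6-(2-bromo-3,4,5-trimethoxyphenyl)-5-methyl-5,6-dihydro-2H-pyran-2-one | C1=C[C@H](C)[C@@H](OC1=O)c2cc(OC)c(OC)c(OC)c2Br | intermediate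
5 | (4R,5S,6R)-6-(2-bromo-3,4,5-trimethoxyphenyl)-4,5-dimethyltetrahydro-2H-pyran-2-one | O=C1C[C@@H](C)[C@H](C)[C@@H](O1)c2cc(OC)c(OC)c(OC)c2Br | intermediate
6 | (3R,4S,5R)-5-(2-bromo-3,4,5-trimethoxyphenyl)-5-hydroxy-N-methoxy-N,3,4-trimethylpentanamide | CON(C)C(=O)C[C@@H](C)[C@H](C)[C@@H](O)c1cc(OC)c(OC)c(OC)c1Br | intermediate
7 | (3R,4S,5R)-5-(2-bromo-3,4,5-trimethoxyphenyl)-N-methoxy-N,3,4-trimethyl-5-[(triisopropylsilyl)oxy]pentanamide | CON(C)C(=O)C[C@@H](C)[C@H](C)[C@@H](O[Si](C(C)C)(C(C)C)C(C)C)c1cc(OC)c(OC)c(OC)c1Br | intermediate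
8 | methyl vinyl ether | COC=C | starting material
9 | 3-(trimethylsilyl)prop-2-ynal | C[Si](C)(C)C#CC=O | starting material
10 | (1-methoxyvinyl)lithium | [Li]C(=C)OC | intermediate
11 | 4-methoxy-1-(trimethylsilyl)pent-4-en-1-yn-3-ol (racemic) | C=C(OC)C(O)C#C[Si](C)(C)C | intermediate
12 | tert-butyl{[4-methoxy-1-(trimethylsilyl)pent-4-en-1-yn-3-yl]oxy}dimethylsilane (racemic) | C=C(OC)C(O[Si](C)(C)C(C)(C)C)C#C[Si](C)(C)C | intermediate
13 | tert-butyl[(4-methoxypent-4-en-1-yn-3-yl)oxy]dimethylsilane (racemic) | C=C(OC)C(O[Si](C)(C)C(C)(C)C)C#C | intermediate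
14 | lithium acetylide of 13 | C=C(OC)C(O[Si](C)(C)C(C)(C)C)C#C[Li] | intermediate
15 | (8R,9S,10R)-10-(2-bromo-3,4,5-trimethoxyphenyl)-3-[(tert-butyldimethylsilyl)oxy]-2-methoxy-8,9-dimethyl-10-[(triisopropylsilyl)oxy]dec-1-en-4-yn-6-one (both C3 epimers) | C=C(OC)C(O[Si](C)(C)C(C)(C)C)C#CC(=O)C[C@@H](C)[C@H](C)[C@@H](O[Si](C(C)C)(C(C)C)C(C)C)c1cc(OC)c(OC)c(OC)c1Br | intermediate
16 | (4E,8R,9S,10R)-10-(2-bromo-3,4,5-trimethoxyphenyl)-3-[(tert-butyldimethylsilyl)oxy]-2,4-dimethoxy-8,9-dimethyl-10-[(triisopropylsilyl)oxy]deca-1,4-dien-6-one (both C3 epimers) | C=C(OC)C(O[Si](C)(C)C(C)(C)C)/C(OC)=C\C(=O)C[C@@H](C)[C@H](C)[C@@H](O[Si](C(C)C)(C(C)C)C(C)C)c1cc(OC)c(OC)c(OC)c1Br | intermediate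
17 | aryllithium from 16 (Li in place of Br) | C=C(OC)C(O[Si](C)(C)C(C)(C)C)/C(OC)=C\C(=O)C[C@@H](C)[C@H](C)[C@@H](O[Si](C(C)C)(C(C)C)C(C)C)c1cc(OC)c(OC)c(OC)c1[Li] | intermediate
18 | lithium alkoxide with ring B closed (tertiary C5–OLi bearing the (E)-2-methoxyalkenyl chain, both C5 epimers) | [Li]OC1(/C=C(/OC)C(O[Si](C)(C)C(C)(C)C)C(OC)=C)C[C@@H](C)[C@H](C)[C@@H](O[Si](C(C)C)(C(C)C)C(C)C)c2cc(OC)c(OC)c(OC)c21 | intermediate
19 | tertiary trifluoroacetate of 18 | FC(F)(F)C(=O)OC1(/C=C(/OC)C(O[Si](C)(C)C(C)(C)C)C(OC)=C)C[C@@H](C)[C@H](C)[C@@H](O[Si](C(C)C)(C(C)C)C(C)C)c2cc(OC)c(OC)c(OC)c21 | intermediate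
20 | 1-methoxyallyl cation at C5 (benzylic carbenium form, trifluoroacetate ion pair) | C=C(OC)C(O[Si](C)(C)C(C)(C)C)/C(OC)=C\[C+]1C[C@@H](C)[C@H](C)[C@@H](O[Si](C(C)C)(C(C)C)C(C)C)c2cc(OC)c(OC)c(OC)c21.[O-]C(=O)C(F)(F)F | intermediate
21 | (7R,8S,9R)-4'-[(tert-butyldimethylsilyl)oxy]-2,3,3',4,5'-pentamethoxy-7,8-dimethyl-9-[(triisopropylsilyl)oxy]-6,7,8,9-tetrahydrospiro[benzo[7]annulene-5,1'-cyclohexa[2,5]diene] (both C4' epimers) | COC1=CC2(C=C(OC)C1O[Si](C)(C)C(C)(C)C)C[C@@H](C)[C@H](C)[C@@H](O[Si](C(C)C)(C(C)C)C(C)C)c1cc(OC)c(OC)c(OC)c12 | intermediate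
22 | (7R,8S,9R)-2,3,3',4,5'-pentamethoxy-7,8-dimethyl-9-[(triisopropylsilyl)oxy]-6,7,8,9-tetrahydrospiro[benzo[7]annulene-5,1'-cyclohexa[2,5]dien]-4'-one | COC1=CC2(C=C(OC)C1=O)C[C@@H](C)[C@H](C)[C@@H](O[Si](C(C)C)(C(C)C)C(C)C)c1cc(OC)c(OC)c(OC)c12 | intermediate
23 | (7R,8S,9R)-9-hydroxy-2,3,3',4,5'-pentamethoxy-7,8-dimethyl-6,7,8,9-tetrahydrospiro[benzo[7]annulene-5,1'-cyclohexa[2,5]dien]-4'-one | COC1=CC2(C=C(OC)C1=O)C[C@@H](C)[C@H](C)[C@@H](O)c1cc(OC)c(OC)c(OC)c12 | target

**Step count and risks**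

Total steps: 14. Longest linear sequence: 11 (steps 1–6 and 10–14 from aldehyde 1; the alkyne branch is steps 7–9).

Steps most likely to fail:

Step 12 (proposed new method). Possible failures are attack of t-BuLi on the carbonyl before exchange, proton transfer from C6 to aryllithium 17 instead of ring closure, or capture of cation 20 by a silyl ether oxygen with loss of the silyl group. The fallback sets out from 7 and returns at 22, building ring C by known annulation chemistry. Parham cyclization of the Weinreb amide (t-BuLi, THF, −78 °C) should give the benzosuberone F1. Corey–Chaykovsky methylenation (Me3SI, KN(SiMe3)2, THF) should give the spiro-epoxide F2, and Meinwald rearrangement (MgBr2·OEt2, CH2Cl2) the α-aryl aldehyde F3. Robinson annulation with methyl vinyl ketone (KOH, EtOH) should give the spiro-cyclohexenone F4, and dehydrogenation with 2-iodoxybenzoic acid (DMSO, 80 °C) the cross-conjugated spiro-dienone F5. Double nucleophilic epoxidation (H2O2, NaOH, MeOH) should give the bis-epoxide F6. NaOMe in MeOH at reflux should then open each epoxy ketone at the α-carbon and dehydrate, giving the 2-methoxy enone on both sides, which is 22.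

Step 13. Possible failures are hydride abstraction at the benzylic C9–H of the electron-rich ring A, addition of DDQ to the enol ethers, or hydrolysis of the enol ethers by the acidic hydroquinone. The fallback sets out from 21 and returns at 22 by separating deprotection from oxidation. TBAF (1 equiv, THF, 0 °C) should remove the less hindered TBS ether in the presence of the TIPS ether to give the doubly allylic carbinol F7, and Dess–Martin periodinane with NaHCO3 (CH2Cl2, 0 °C) should oxidise it to 22.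

Step 14. Possible failures are slow cleavage of the very hindered silyl ether, with ionisation at the benzylic C9 under prolonged acid or, under basic fluoride, conjugate addition of the freed C9 alkoxide to the dienone. The fallback sets out from 21 and returns at 23 by removing both silyl groups before the dienone exists. Excess TBAF (THF, rt) should give the diol F8, and MnO2 (CH2Cl2, rt) should then oxidise the doubly allylic C4' alcohol in preference to the hindered, doubly ortho-substituted benzylic C9 alcohol, giving 23 directly.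

Further compounds
F1 | step 12 | (7R,8S,9R)-2,3,4-trimethoxy-7,8-dimethyl-9-[(triisopropylsilyl)oxy]-6,7,8,9-tetrahydro-5H-benzo[7]annulen-5-one | O=C1C[C@@H](C)[C@H](C)[C@@H](O[Si](C(C)C)(C(C)C)C(C)C)c2cc(OC)c(OC)c(OC)c21
F2 | step 12 | spiro-epoxide of F1, (7R,8S,9R)-2,3,4-trimethoxy-7,8-dimethyl-9-[(triisopropylsilyl)oxy]-6,7,8,9-tetrahydrospiro[benzo[7]annulene-5,2'-oxirane] (both C5 epimers) | C1OC12C[C@@H](C)[C@H](C)[C@@H](O[Si](C(C)C)(C(C)C)C(C)C)c1cc(OC)c(OC)c(OC)c12
F3 | step 12 | (7R,8S,9R)-2,3,4-trimethoxy-7,8-dimethyl-9-[(triisopropylsilyl)oxy]-6,7,8,9-tetrahydro-5H-benzo[7]annulene-5-carbaldehyde (both C5 epimers) | O=CC1C[C@@H](C)[C@H](C)[C@@H](O[Si](C(C)C)(C(C)C)C(C)C)c2cc(OC)c(OC)c(OC)c21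
F4 | step 12 | (7R,8S,9R)-2,3,4-trimethoxy-7,8-dimethyl-9-[(triisopropylsilyl)oxy]-6,7,8,9-tetrahydrospiro[benzo[7]annulene-5,1'-cyclohex[2]en]-4'-one (both C5 epimers) | O=C1C=CC2(CC1)C[C@@H](C)[C@H](C)[C@@H](O[Si](C(C)C)(C(C)C)C(C)C)c1cc(OC)c(OC)c(OC)c12
F5 | step 12 | (7R,8S,9R)-2,3,4-trimethoxy-7,8-dimethyl-9-[(triisopropylsilyl)oxy]-6,7,8,9-tetrahydrospiro[benzo[7]annulene-5,1'-cyclohexa[2,5]dien]-4'-one | O=C1C=CC2(C=C1)C[C@@H](C)[C@H](C)[C@@H](O[Si](C(C)C)(C(C)C)C(C)C)c1cc(OC)c(OC)c(OC)c12
F6 | step 12 | bis-epoxide of F5 at C2'–C3' and C5'–C6' (mixture of epoxide diastereomers) | O=C1C2OC2C3(C4OC14)C[C@@H](C)[C@H](C)[C@@H](O[Si](C(C)C)(C(C)C)C(C)C)c1cc(OC)c(OC)c(OC)c13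
F7 | step 13 | (7R,8S,9R)-2,3,3',4,5'-pentamethoxy-7,8-dimethyl-9-[(triisopropylsilyl)oxy]-6,7,8,9-tetrahydrospiro[benzo[7]annulene-5,1'-cyclohexa[2,5]dien]-4'-ol (both C4' epimers) | COC1=CC2(C=C(OC)C1O)C[C@@H](C)[C@H](C)[C@@H](O[Si](C(C)C)(C(C)C)C(C)C)c1cc(OC)c(OC)c(OC)c12
F8 | step 14 | (7R,8S,9R)-2,3,3',4,5'-pentamethoxy-7,8-dimethyl-6,7,8,9-tetrahydrospiro[benzo[7]annulene-5,1'-cyclohexa[2,5]diene]-4',9-diol (both C4' epimers) | COC1=CC2(C=C(OC)C1O)C[C@@H](C)[C@H](C)[C@@H](O)c1cc(OC)c(OC)c(OC)c12
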